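Readings and results are simulated with constants of no real substance.

Start with the easy part: the starting material falls like a discharging capacitor. Sunday's and Monday's runs, at very different charges, both leave nearly the same percentage at the same time, 38.0% and 37.9% after 8.00 min.

| setting | Sunday's | Monday's | south-east | east | south-west | north-east | north-west |
|---|---|---|---|---|---|---|---|
| starting material | 0.065 M | 0.47 M | 0.12 M | 0.20 M | 0.25 M | 0.40 M | 0.60 M |
| first nucleophile | 1.6 M | 1.6 M | 1.60 M | 1.60 M | 1.60 M | 1.60 M | 1.60 M |
| second nucleophile | 1.2 M | 1.2 M | 1.20 M | 1.20 M | 1.20 M | 1.20 M | 1.20 M |
| remark | run made earlier | run made earlier |  |  |  |  |  |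
| time |  |  | 12 min | 12 min | 12 min | 12 min | 12 min |

| run | time / min | target / % | starting material / % |
|---|---|---|---|
| Sunday's | 1.50 | 2.7 | 83.7 |
| Sunday's | 3.00 | 6.0 | 70.1 |
| Sunday's | 5.00 | 10.2 | 54.4 |
| Sunday's | 6.00 | 11.3 | 48.8 |
| Sunday's | 8.00 | 13.9 | 38.0 |
| Monday's | 0.667 | 1.2 | 92.6 |
| Monday's | 1.33 | 2.9 | 85.2 |
| Monday's | 2.50 | 4.9 | 74.5 |
| Monday's | 4.00 | 8.0 | 62.1 |
| Monday's | 8.00 | 14.4 | 37.9 |

(standard deviation of a reading: 0.3 percentage points)

- target is meant together with its crystals
- solid, in amounts per volume of the solution: crystals
- the numbers in the tables scatter by 0.3 percentage points (one standard deviation)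
- on the list of suspects stand: starting material -> intermediate; first nucleophile + intermediate -> target; second nucleophile + intermediate -> other capture product; intermediate -> solvolysis product; first nucleophile <-> dormant form; crystals <-> target
- the concentration of target that is asked is that of its free form alone
- "hardly changes" means that all values lie within two and a half points (for a concentration: within two and a half percent of the largest)

- [target] (only what is free in solution) at the end for south-east, east, south-west, north-east, north-west, in this order
- how that number moves from the first to the last of them (falls, then rises / rises, then falls / falls all the way / rises all the way / hardly changes)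

From Sunday's reading I take a rate constant of 0.121 /min, a time constant of 8.26 min, so 23.4% of the starting material stands at 12 min. Next comes the selectivity, the target made per starting material consumed. At 8.00 min it reads 22.4% on Sunday and 23.2% on Monday, with a mean of 22.8%. Multiplying that by the part consumed gives the end yield f, 17.5%, the fraction of the charge that is target at 12 min, crystals counted.

So I reckon target plus crystals at 0.0210 M in the south-east flask and 0.105 M in the north-west flask. The readings don't show how that total splits between solution and solid.

The forecast gives free target as 0.021 M, 0.035 M, 0.044 M, 0.07 M, 0.105 M, which rises all the way, and says “My best estimate is no cap”.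

The flasks give 0.00772 M, 0.00800 M, 0.00817 M, 0.00871 M, 0.00944 M, which also rises all the way.

    starting material → intermediate (k = 0.120 /min)
    first nucleophile + intermediate → target (k = 0.510 /M/min)
    second nucleophile + intermediate → other capture product (k = 1.30 /M/min)
    intermediate → solvolysis product (k = 0.930 /min)
    first nucleophile ⇌ dormant form (K = 0.0950, k = 0.150 /min)
    crystals ⇌ target, rate k6*(cs6 - [target]) while solid is left; crystals form when [target] > cs6 (solubility = 7.30 mM, k = 2.10 /min)

Take away the limit on how little target dissolves, and the north-west flask ends at 0.106 M of free target instead of 0.00944 M. That is the largest single effect, and it lands close to f times the charge, 0.105 M. So f still gives the total, while free target in the north-west flask stands at 0.00944 M, which is 2.14 mM above the solubility of 7.3 mM. Subtracting the free part from f, the north-west flask holds 15.9% of its charge as crystals, where the table has 16.2%. The same subtraction on the south-east flask gives 11.0%, where the table has 11.1%.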